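## Retrosynthetic overview

1. The ring oxirane is made last by epoxidising the 1(10)-olefin. Before that, the C3 and C8 esters are attached from bought (R)-2-methylbutanoic acid and from epoxytiglic acid made from ethyl (S)-3-hydroxybutanoate.
2. The α-methylene 6α,12-lactone comes from an 8β,12-lactone by relactonisation. The 8β,12-lactone comes from a methyl lactol ether fused cis to the ten-membered ketone.
3. The ten-membered ring (C8–C9 bond) is formed by an anionic oxy-Cope rearrangement of a trans-1,2-dialkenylcyclohexenol. This step also sets the 1(10)E olefin and C8, and keeps the 4Z olefin from the six-membered ring.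
4. The cyclohexenol comes from a carvone-derived 4-silyloxy enone and a lithiated 2-methoxy-2,3-dihydrofuran.
5. Ring order: cyclohexene (bought in carvone), then ten-membered ring with fused acetal ring, then γ-lactone, then ring oxirane.

Assumption: (R)-carvone, ethyl (S)-3-hydroxybutanoate and (R)-2-methylbutanoic acid are bought as single enantiomers. Bromide 12 is used racemic because its acetal carbon ends as the lactone carbonyl, so 20–24 are epimer mixtures at that carbon only.

Germacrane numbering is used for ten-membered-ring compounds: C1–C10 ring, C11–C13 lactone carbons, C14 on C10, C15 on C4.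

## Route

**Fragment A: epoxytiglic acid**

Step 1
Reactants: 1 ethyl (S)-3-hydroxybutanoate
Product: 3 ethyl (2S,3S)-3-hydroxy-2-methylbutanoate, via dilithium alkoxide enolate 2 (not isolated)
Conditions: LiN(iPr)2 (2.2 equiv), THF, −50 → −20 °C; MeI, DMPU, −20 → 0 °C; AcOH
Reagents that add atoms: iodomethane, CI
Why: Fráter–Seebach alkylation; the chelated dianion is methylated anti to the C3 methyl, which sets C2 as S (anti product).

Step 2
Reactants: 3 ethyl (2S,3S)-3-hydroxy-2-methylbutanoate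
Product: 5 ethyl (2S,3S)-2,3-dihydroxy-2-methylbutanoate, via dilithium alkoxide enolate 4 (not isolated)
Conditions: LiN(iPr)2 (2.2 equiv), THF, −78 → −20 °C; (±)-trans-2-(phenylsulfonyl)-3-phenyloxaziridine, −78 °C; AcOH
Reagents that add atoms: trans-2-(phenylsulfonyl)-3-phenyloxaziridine (racemic), O=S(=O)(c1ccccc1)N1OC1c1ccccc1
Why: Electrophilic enolate hydroxylation (Davis) of the same chelated dianion; oxygen enters on the face anti to the C3 methyl, as the methyl did in step 1, giving the quaternary 2S centre.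

Step 3
Reactants: 5 ethyl (2S,3S)-2,3-dihydroxy-2-methylbutanoate
Product: 6 ethyl (2S,3S)-2-hydroxy-3-(methanesulfonyloxy)-2-methylbutanoate
Conditions: MsCl, Et3N, CH2Cl2, −10 °C
Reagents that add atoms: methanesulfonyl chloride, CS(=O)(=O)Cl
Why: Sulfonylation is selective for the secondary hydroxyl; the tertiary α-hydroxy ester hydroxyl does not react.

Step 4
Reactants: 6 ethyl (2S,3S)-2-hydroxy-3-(methanesulfonyloxy)-2-methylbutanoate
Product: 8 (2S,3R)-2,3-dimethyloxirane-2-carboxylic acid (epoxytiglic acid; methyls cis), via epoxy ester 7 (not isolated)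
Conditions: KOH (3 equiv), EtOH/H2O, 0 °C → rt; then 1 M HCl to pH 3, 0 °C
Reagents that add atoms: potassium hydroxide, [K+].[OH-]
Why: Intramolecular Williamson closure (3-exo-tet SN2) inverts C3 to give the cis-dimethyl oxirane (3R); the non-enolisable glycidic ester is then saponified.

**Fragment B: vinyl bromide**

Step 5
Reactants: 9 2,5-dimethoxytetrahydrofuran
Product: 10 2-methoxy-2,3-dihydrofuran
Conditions: quinolinium tosylate (cat.), neat, 160 °C, product distilled out
Reagents that add atoms: none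
Why: Acid-catalysed elimination of methanol from one acetal gives the cyclic enol ether; distillation prevents loss of the second methanol.

Step 6
Reactants: 10 2-methoxy-2,3-dihydrofuran
Product: 12 4-bromo-2-methoxy-2,3-dihydrofuran, via dibromide 11 (not isolated)
Conditions: Br2, CH2Cl2, −78 °C; then Et3N, −78 °C → rt
Reagents that add atoms: bromine, BrBr
Why: Bromine adds to the enol ether; the anomeric bromide ionises and the oxocarbenium ion loses the β-proton (E1-type dehydrobromination) to give the β-bromo enol ether.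

**Main line**

Step 7
Reactants: 13 (R)-carvone
Product: 14 (1R,5R)-cis-carveol
Conditions: NaBH4, CeCl3·7H2O, MeOH, −78 → 0 °C
Reagents that add atoms: none
Why: Luche 1,2-reduction; hydride is delivered anti to the isopropenyl-bearing side, giving the cis alcohol (1R) with high selectivity.

Step 8
Reactants: 14 (1R,5R)-cis-carveol
Product: 15 (1S,5R)-2-methyl-5-(prop-1-en-2-yl)cyclohex-2-en-1-yl 4-nitrobenzoate
Conditions: 4-nitrobenzoic acid, PPh3, DIAD, THF, 0 °C → rt
Reagents that add atoms: 4-nitrobenzoic acid, OC(=O)c1ccc(cc1)[N+](=O)[O-]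
Why: Mitsunobu reaction; SN2 displacement of the alkoxyphosphonium inverts C1 to S, giving the trans relationship needed later between C3–O and the Cope chair.

Step 9
Reactants: 15 (1S,5R)-2-methyl-5-(prop-1-en-2-yl)cyclohex-2-en-1-yl 4-nitrobenzoate
Product: 16 (1S,5R)-trans-carveol
Conditions: K2CO3 (cat.), MeOH, rt
Reagents that add atoms: none
Why: Transesterification (methanolysis) of the activated benzoate; no stereocentre is touched.

Step 10
Reactants: 16 (1S,5R)-trans-carveol
Product: 17 tert-butyldimethyl{[(1S,5R)-2-methyl-5-(prop-1-en-2-yl)cyclohex-2-en-1-yl]oxy}silane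
Conditions: TBSCl, imidazole, DMF, rt
Reagents that add atoms: tert-butyldimethylsilyl chloride, C[Si](C)(Cl)C(C)(C)C
Why: Standard silylation; the ether survives organolithium, KH, chromic acid and LiN(iPr)2 later on.

Step 11
Reactants: 17 tert-butyldimethyl{[(1S,5R)-2-methyl-5-(prop-1-en-2-yl)cyclohex-2-en-1-yl]oxy}silane
Product: 18 (4S,6R)-4-(tert-butyldimethylsilyloxy)-3-methyl-6-(prop-1-en-2-yl)cyclohex-2-en-1-one
Conditions: CrO3, 3,5-dimethylpyrazole, CH2Cl2, −20 °C
Reagents that add atoms: chromium trioxide, O=[Cr](=O)=O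
Why: Allylic oxidation of the only ring CH2 next to the =CH terminus of the trisubstituted olefin (as in limonene to isopiperitenone); the silyloxy-bearing allylic CH is hindered.

Step 12
Reactants: 12 4-bromo-2-methoxy-2,3-dihydrofuran; 18 (4S,6R)-4-(tert-butyldimethylsilyloxy)-3-methyl-6-(prop-1-en-2-yl)cyclohex-2-en-1-one
Product: 20 (1R,4S,6R)-4-(tert-butyldimethylsilyloxy)-1-(2-methoxy-2,3-dihydrofuran-4-yl)-3-methyl-6-(prop-1-en-2-yl)cyclohex-2-en-1-ol, via vinyllithium 19 (not isolated)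
Conditions: 12, t-BuLi (2 equiv), THF/Et2O, −78 °C; then 18, −78 °C; H2O
Reagents that add atoms: none
Why: Bromine–lithium exchange, then 1,2-addition to the enone; equatorial attack trans to the adjacent isopropenyl group gives the trans-1,2-dialkenyl carbinol (1R).

Step 13
Reactants: 20 (1R,4S,6R)-4-(tert-butyldimethylsilyloxy)-1-(2-methoxy-2,3-dihydrofuran-4-yl)-3-methyl-6-(prop-1-en-2-yl)cyclohex-2-en-1-ol
Product: 23 3β-(tert-butyldimethylsilyloxy)-8β,12-epoxy-12-methoxy-13-norgermacra-1(10)E,4Z-dien-6-one (7αH,8αH; ten-membered enone cis-fused at C7–C8 to a 2-methoxytetrahydrofuran), via potassium alkoxide 21 (not isolated), via potassium enolate 22 (not isolated)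
Conditions: KH, 18-crown-6, THF, 0 → 45 °C; then AcOH, −78 °C
Reagents that add atoms: none
Why: Anionic oxy-Cope [3,3]-sigmatropic rearrangement through a chair with both alkenyl groups equatorial forms the C8–C9 bond and the ten-membered ring with a new 1(10)E olefin and the ring 4Z olefin kept. The C1 stereocentre is relayed to C8 (ring oxygen equatorial, 8R), and the C8–O bond lies in the enolate plane so β-elimination is blocked. Protonation from the outer face, syn to H8, gives the cis-fused 7R centre.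

Step 14
Reactants: 23 3β-(tert-butyldimethylsilyloxy)-8β,12-epoxy-12-methoxy-13-norgermacra-1(10)E,4Z-dien-6-one
Product: 25 3β-(tert-butyldimethylsilyloxy)-6-oxo-13-norgermacra-1(10)E,4Z-dien-8β,12-olide, via lactol 24 (not isolated)
Conditions: CrO3, H2SO4, H2O/acetone (Jones), −10 °C, 20 min
Reagents that add atoms: water, O
Why: Jones oxidation of a methyl lactol ether: acid hydrolysis to the lactol and chromic acid oxidation to the γ-lactone; ketone, olefins and the secondary silyl ether tolerate the short cold exposure.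

Step 15
Reactants: 25 3β-(tert-butyldimethylsilyloxy)-6-oxo-13-norgermacra-1(10)E,4Z-dien-8β,12-olide
Product: 28 3β-(tert-butyldimethylsilyloxy)-8β-hydroxy-13-norgermacra-1(10)E,4Z-dien-6α,12-olide (trans-fused lactone; 6βH,7αH), via hydroxy 8,12-lactone 26 (not isolated), via lithium dihydroxy carboxylate 27 (not isolated)
Conditions: NaBH4, CeCl3·7H2O, MeOH, −78 °C; then LiOH, THF/H2O, rt; then 1 M HCl to pH 3, rt
Reagents that add atoms: none
Why: Luche reduction puts hydride on the outer face of the C6 carbonyl (the H7 side; C11 and the ring block the other), giving the 6α-alcohol (6R). Saponification and acidification then let the dihydroxy acid relactonise onto O6 (translactonisation), the closure preferred for 6α,8β-dihydroxy germacranoic acids.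

Step 16
Reactants: 28 3β-(tert-butyldimethylsilyloxy)-8β-hydroxy-13-norgermacra-1(10)E,4Z-dien-6α,12-olide
Product: 31 3β-(tert-butyldimethylsilyloxy)-8β-hydroxygermacra-1(10)E,4Z,11(13)-trien-6α,12-olide, via Mannich base 29 (not isolated), via trimethylammonium iodide 30 (not isolated)
Conditions: LiN(iPr)2 (2.5 equiv), THF, −78 °C; CH2=NMe2+ I−, −78 → 0 °C; MeOH then MeI, rt; aq. NaHCO3
Reagents that add atoms: N,N-dimethylmethyleneiminium iodide (Eschenmoser's salt), C=[N+](C)C.[I-]
Why: Mannich aminomethylation of the alkoxide–lactone enolate dianion, N-quaternisation and base-induced elimination (E1cB) give the α-methylene lactone; the C11 centre is lost so its configuration does not matter.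

Step 17
Reactants: 8 (2S,3R)-2,3-dimethyloxirane-2-carboxylic acid; 31 3β-(tert-butyldimethylsilyloxy)-8β-hydroxygermacra-1(10)E,4Z,11(13)-trien-6α,12-olide
Product: 33 3β-(tert-butyldimethylsilyloxy)-8β-[(2S,3R)-2,3-epoxy-2-methylbutanoyloxy]germacra-1(10)E,4Z,11(13)-trien-6α,12-olide, via mixed anhydride 32 (not isolated)
Conditions: 8, 2,4,6-trichlorobenzoyl chloride, Et3N, THF, 0 °C; then 31, DMAP, PhMe, rt
Reagents that add atoms: none
Why: Yamaguchi esterification; the hindered secondary alcohol attacks the aliphatic carbonyl of the mixed anhydride, and the acid has no α-hydrogen so its stereocentres cannot epimerise.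

Step 18
Reactants: 33 3β-(tert-butyldimethylsilyloxy)-8β-[(2S,3R)-2,3-epoxy-2-methylbutanoyloxy]germacra-1(10)E,4Z,11(13)-trien-6α,12-olide
Product: 34 8β-[(2S,3R)-2,3-epoxy-2-methylbutanoyloxy]-3β-hydroxygermacra-1(10)E,4Z,11(13)-trien-6α,12-olide
Conditions: HF·pyridine, pyridine, THF, 0 °C → rt
Reagents that add atoms: none
Why: Buffered fluoride desilylation; the ester-deactivated oxirane and the α-methylene lactone tolerate these non-basic conditions.

Step 19
Reactants: 34 8β-[(2S,3R)-2,3-epoxy-2-methylbutanoyloxy]-3β-hydroxygermacra-1(10)E,4Z,11(13)-trien-6α,12-olide; 35 (R)-2-methylbutanoic acid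
Product: 36 8β-[(2S,3R)-2,3-epoxy-2-methylbutanoyloxy]-3β-[(R)-2-methylbutanoyloxy]germacra-1(10)E,4Z,11(13)-trien-6α,12-olide
Conditions: 35, DCC, DMAP (cat.), CH2Cl2, 0 °C → rt
Reagents that add atoms: none
Why: Steglich esterification with retention at C3; low DMAP loading and low temperature keep the α-stereocentre of the acid intact.

Step 20
Reactants: 36 8β-[(2S,3R)-2,3-epoxy-2-methylbutanoyloxy]-3β-[(R)-2-methylbutanoyloxy]germacra-1(10)E,4Z,11(13)-trien-6α,12-olide
Product: 37 target, (1R,3S,6R,7R,8R,10R)-1β,10α-epoxy-8β-[(2S,3R)-2,3-epoxy-2-methylbutanoyloxy]-3β-[(R)-2-methylbutanoyloxy]germacra-4Z,11(13)-dien-6α,12-olide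
Conditions: mCPBA (1.05 equiv), NaHCO3, CH2Cl2, −10 → 0 °C
Reagents that add atoms: 3-chloroperoxybenzoic acid, OOC(=O)c1cccc(Cl)c1
Why: Prilezhaev epoxidation of the only electron-rich olefin; the 4,5-olefin is deactivated by two allylic acyloxy groups and the methylene is conjugated. Peracid attacks the outer face of the E-olefin in the conformer with C14 on the β face, giving the trans 1β,10α-oxirane (1R,10R).

## Compound list

1 | ethyl (S)-3-hydroxybutanoate | CCOC(=O)C[C@H](C)O | starting material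
2 | dilithium alkoxide enolate of 1 | CCOC([O-])=C[C@H](C)[O-].[Li+].[Li+] | intermediate
3 | ethyl (2S,3S)-3-hydroxy-2-methylbutanoate | CCOC(=O)[C@@H](C)[C@H](C)O | intermediate
4 | dilithium alkoxide enolate of 3 | CCOC([O-])=C(C)[C@H](C)[O-].[Li+].[Li+] | intermediate
5 | ethyl (2S,3S)-2,3-dihydroxy-2-methylbutanoate | CCOC(=O)[C@@](C)(O)[C@H](C)O | intermediate
6 | ethyl (2S,3S)-2-hydroxy-3-(methanesulfonyloxy)-2-methylbutanoate | CCOC(=O)[C@@](C)(O)[C@H](C)OS(C)(=O)=O | intermediate
7 | ethyl (2S,3R)-2,3-dimethyloxirane-2-carboxylate (methyls cis) | CCOC(=O)[C@@]1(C)O[C@@H]1C | intermediate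
8 | (2S,3R)-2,3-dimethyloxirane-2-carboxylic acid (epoxytiglic acid) | OC(=O)[C@@]1(C)O[C@@H]1C | intermediate
9 | 2,5-dimethoxytetrahydrofuran (cis/trans mixture) | COC1CCC(OC)O1 | starting material
10 | 2-methoxy-2,3-dihydrofuran (racemic) | COC1CC=CO1 | intermediate
11 | 2,3-dibromo-5-methoxytetrahydrofuran (isomer mixture) | COC1CC(Br)C(Br)O1 | intermediate
12 | 4-bromo-2-methoxy-2,3-dihydrofuran (racemic) | COC1CC(Br)=CO1 | intermediate
13 | (R)-carvone | CC1=CC[C@H](CC1=O)C(C)=C | starting material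
14 | (1R,5R)-cis-carveol | CC1=CC[C@@H](C(C)=C)C[C@H]1O | intermediate
15 | (1S,5R)-2-methyl-5-(prop-1-en-2-yl)cyclohex-2-en-1-yl 4-nitrobenzoate | CC1=CC[C@@H](C(C)=C)C[C@@H]1OC(=O)c1ccc(cc1)[N+](=O)[O-] | intermediate
16 | (1S,5R)-trans-carveol | CC1=CC[C@@H](C(C)=C)C[C@@H]1O | intermediate
17 | tert-butyldimethyl{[(1S,5R)-2-methyl-5-(prop-1-en-2-yl)cyclohex-2-en-1-yl]oxy}silane | CC1=CC[C@@H](C(C)=C)C[C@@H]1O[Si](C)(C)C(C)(C)C | intermediate
18 | (4S,6R)-4-(tert-butyldimethylsilyloxy)-3-methyl-6-(prop-1-en-2-yl)cyclohex-2-en-1-one | CC1=CC(=O)[C@@H](C(C)=C)C[C@@H]1O[Si](C)(C)C(C)(C)C | intermediate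
19 | (2-methoxy-2,3-dihydrofuran-4-yl)lithium | [Li]C1=COC(OC)C1 | intermediate
20 | (1R,4S,6R)-4-(tert-butyldimethylsilyloxy)-1-(2-methoxy-2,3-dihydrofuran-4-yl)-3-methyl-6-(prop-1-en-2-yl)cyclohex-2-en-1-ol (acetal epimers) | CC1=C[C@](O)(C2=COC(OC)C2)[C@@H](C(C)=C)C[C@@H]1O[Si](C)(C)C(C)(C)C | intermediate
21 | potassium alkoxide of 20 | CC1=C[C@]([O-])(C2=COC(OC)C2)[C@@H](C(C)=C)C[C@@H]1O[Si](C)(C)C(C)(C)C.[K+] | intermediate
22 | potassium C6-enolate of 23 (C6=C7 with C5 trans to C8) | C/C1=C/C(/[O-])=C2\CC(OC)O[C@@H]2C/C(C)=C/C[C@@H]1O[Si](C)(C)C(C)(C)C.[K+] | intermediate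
23 | 3β-(tert-butyldimethylsilyloxy)-8β,12-epoxy-12-methoxy-13-norgermacra-1(10)E,4Z-dien-6-one (7αH,8αH; C12 epimers) | O=C1/C=C(/C)[C@@H](O[Si](C)(C)C(C)(C)C)C/C=C(\C)C[C@H]2OC(OC)C[C@@H]12 | intermediate
24 | 3β-(tert-butyldimethylsilyloxy)-8β,12-epoxy-12-hydroxy-13-norgermacra-1(10)E,4Z-dien-6-one (lactol) | O=C1/C=C(/C)[C@@H](O[Si](C)(C)C(C)(C)C)C/C=C(\C)C[C@H]2OC(O)C[C@@H]12 | intermediate
25 | 3β-(tert-butyldimethylsilyloxy)-6-oxo-13-norgermacra-1(10)E,4Z-dien-8β,12-olide (cis-fused) | O=C1/C=C(/C)[C@@H](O[Si](C)(C)C(C)(C)C)C/C=C(\C)C[C@H]2OC(=O)C[C@@H]12 | intermediate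
26 | 3β-(tert-butyldimethylsilyloxy)-6α-hydroxy-13-norgermacra-1(10)E,4Z-dien-8β,12-olide | O[C@@H]1/C=C(/C)[C@@H](O[Si](C)(C)C(C)(C)C)C/C=C(\C)C[C@H]2OC(=O)C[C@@H]12 | intermediate
27 | lithium 3β-(tert-butyldimethylsilyloxy)-6α,8β-dihydroxy-13-norgermacra-1(10)E,4Z-dien-12-oate | O[C@@H]1/C=C(/C)[C@@H](O[Si](C)(C)C(C)(C)C)C/C=C(\C)C[C@@H](O)[C@H]1CC(=O)[O-].[Li+] | intermediate
28 | 3β-(tert-butyldimethylsilyloxy)-8β-hydroxy-13-norgermacra-1(10)E,4Z-dien-6α,12-olide (trans-fused) | C1C(=O)O[C@@H]2/C=C(/C)[C@@H](O[Si](C)(C)C(C)(C)C)C/C=C(\C)C[C@@H](O)[C@@H]12 | intermediate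
29 | 13-(dimethylamino)-3β-(tert-butyldimethylsilyloxy)-8β-hydroxy-11,13-dihydrogermacra-1(10)E,4Z-dien-6α,12-olide (C11 epimers) | CN(C)CC1C(=O)O[C@@H]2/C=C(/C)[C@@H](O[Si](C)(C)C(C)(C)C)C/C=C(\C)C[C@@H](O)[C@@H]12 | intermediate
30 | trimethylammonium iodide of 29 | C[N+](C)(C)CC1C(=O)O[C@@H]2/C=C(/C)[C@@H](O[Si](C)(C)C(C)(C)C)C/C=C(\C)C[C@@H](O)[C@@H]12.[I-] | intermediate
31 | 3β-(tert-butyldimethylsilyloxy)-8β-hydroxygermacra-1(10)E,4Z,11(13)-trien-6α,12-olide | C=C1C(=O)O[C@@H]2/C=C(/C)[C@@H](O[Si](C)(C)C(C)(C)C)C/C=C(\C)C[C@@H](O)[C@@H]12 | intermediate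
32 | (2S,3R)-2,3-dimethyloxirane-2-carboxylic 2,4,6-trichlorobenzoic anhydride | O=C(OC(=O)c1c(Cl)cc(Cl)cc1Cl)[C@@]1(C)O[C@@H]1C | intermediate
33 | 3β-(tert-butyldimethylsilyloxy)-8β-[(2S,3R)-2,3-epoxy-2-methylbutanoyloxy]germacra-1(10)E,4Z,11(13)-trien-6α,12-olide | C=C1C(=O)O[C@@H]2/C=C(/C)[C@@H](O[Si](C)(C)C(C)(C)C)C/C=C(\C)C[C@@H](OC(=O)[C@@]3(C)O[C@@H]3C)[C@@H]12 | intermediate
34 | 8β-[(2S,3R)-2,3-epoxy-2-methylbutanoyloxy]-3β-hydroxygermacra-1(10)E,4Z,11(13)-trien-6α,12-olide | C=C1C(=O)O[C@@H]2/C=C(/C)[C@@H](O)C/C=C(\C)C[C@@H](OC(=O)[C@@]3(C)O[C@@H]3C)[C@@H]12 | intermediate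
35 | (R)-2-methylbutanoic acid | CC[C@@H](C)C(=O)O | starting material
36 | 8β-[(2S,3R)-2,3-epoxy-2-methylbutanoyloxy]-3β-[(R)-2-methylbutanoyloxy]germacra-1(10)E,4Z,11(13)-trien-6α,12-olide | C=C1C(=O)O[C@@H]2/C=C(/C)[C@@H](OC(=O)[C@H](C)CC)C/C=C(\C)C[C@@H](OC(=O)[C@@]3(C)O[C@@H]3C)[C@@H]12 | intermediate
37 | (1R,3S,6R,7R,8R,10R)-1β,10α-epoxy-8β-[(2S,3R)-2,3-epoxy-2-methylbutanoyloxy]-3β-[(R)-2-methylbutanoyloxy]germacra-4Z,11(13)-dien-6α,12-olide | C=C1C(=O)O[C@@H]2/C=C(/C)[C@@H](OC(=O)[C@H](C)CC)C[C@H]3O[C@]3(C)C[C@@H](OC(=O)[C@@]3(C)O[C@@H]3C)[C@@H]12 | target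

## Step count and risks

Total step count: 20 (fragment A 4, fragment B 2, main line 14).
Longest linear sequence: 14 steps (13 → 37, steps 7–20).

The macrocyclic stereochemical outcomes (steps 13, 15 and 20) rest on hand conformational analysis and analogy to known germacranolide chemistry, not on modelling or experiment.

Three steps most likely to fail:

**Step 11 (allylic oxidation).** Chromium may attack the silyloxy-bearing CH or the isopropenyl group, or over-oxidise the doubly activated C6–H of 18. The fallback sets out from 17 and comes back at 18 by oxygen transposition. Sensitised photo-oxygenation of 17 (O2, tetraphenylporphyrin, hν, CH2Cl2, 0 °C; Schenck ene reaction on the trisubstituted ring olefin) gives the tertiary allylic hydroperoxide F1. PPh3 reduces it to the tertiary allylic alcohol F2. Pyridinium chlorochromate (C5H5NH)[CrO3Cl] in CH2Cl2 then effects the oxidative 1,3-transposition (Babler–Dauben) to 18.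

**Step 13 (anionic oxy-Cope).** The potassium alkoxide may fragment, or the enolate may decompose or epimerise at the temperature the rearrangement needs. The fallback sets out from 20 and comes back at 23 under neutral conditions. N-(trimethylsilyl)imidazole gives the trimethylsilyl ether F3. Heating in degassed decalin at about 200 °C in a base-washed sealed tube gives, by siloxy-Cope rearrangement, the ten-membered trimethylsilyl enol ether F4. HF·pyridine in THF at −78 °C protonates C7 from the outer face to give 23.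

**Step 15 (reduction and relactonisation).** The dihydroxy acid may stay as, or return to, the cis 8β,12-lactone, or give mixtures. The fallback sets out from 23 and comes back at 28; it frees and blocks O8 before O6 exists, so only O6 can lactonise.
- 1,3-Propanedithiol and BF3·OEt2 (CH2Cl2, −40 °C) open the lactol ether of 23 to the dithiane hydroxy ketone F5.
- TESCl and imidazole give the 8-O-triethylsilyl ether F6.
- Luche reduction (NaBH4, CeCl3·7H2O) gives the 6α-alcohol F7.
- PhI(OCOCF3)2 in aqueous MeCN removes the dithiane, and the aldehyde closes onto the only free hydroxyl to give the 6α,12-lactol F8.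
- TEMPO and PhI(OAc)2 oxidise it to the 6α,12-lactone F9.
- PPTS in MeOH at 0 °C removes the triethylsilyl group selectively to give 28.

## Further compounds

F1 | step 11 | tert-butyl{[(1S,5S)-2-hydroperoxy-2-methyl-5-(prop-1-en-2-yl)cyclohex-3-en-1-yl]oxy}dimethylsilane (C2 epimers) | CC1(OO)C=C[C@@H](C(C)=C)C[C@@H]1O[Si](C)(C)C(C)(C)C
F2 | step 11 | (6S,4S)-6-(tert-butyldimethylsilyloxy)-1-methyl-4-(prop-1-en-2-yl)cyclohex-2-en-1-ol (C1 epimers) | CC1(O)C=C[C@@H](C(C)=C)C[C@@H]1O[Si](C)(C)C(C)(C)C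
F3 | step 13 | trimethylsilyl ether of 20 | CC1=C[C@](O[Si](C)(C)C)(C2=COC(OC)C2)[C@@H](C(C)=C)C[C@@H]1O[Si](C)(C)C(C)(C)C
F4 | step 13 | trimethylsilyl enol ether of 23 (C6=C7 with C5 trans to C8) | C/C1=C/C(/O[Si](C)(C)C)=C2\CC(OC)O[C@@H]2C/C(C)=C/C[C@@H]1O[Si](C)(C)C(C)(C)C
F5 | step 15 | 3β-(tert-butyldimethylsilyloxy)-8β-hydroxy-12,12-(propane-1,3-diyldithio)-13-norgermacra-1(10)E,4Z-dien-6-one (7αH) | O=C1/C=C(/C)[C@@H](O[Si](C)(C)C(C)(C)C)C/C=C(\C)C[C@@H](O)[C@H]1CC1SCCCS1
F6 | step 15 | 8-O-triethylsilyl ether of F5 | O=C1/C=C(/C)[C@@H](O[Si](C)(C)C(C)(C)C)C/C=C(\C)C[C@@H](O[Si](CC)(CC)CC)[C@H]1CC1SCCCS1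
F7 | step 15 | 6α-alcohol from F6 | O[C@@H]1/C=C(/C)[C@@H](O[Si](C)(C)C(C)(C)C)C/C=C(\C)C[C@@H](O[Si](CC)(CC)CC)[C@H]1CC1SCCCS1
F8 | step 15 | 3β-(tert-butyldimethylsilyloxy)-8β-(triethylsilyloxy)-13-norgermacra-1(10)E,4Z-dien-6α,12-lactol (C12 epimers) | C1C(O)O[C@@H]2/C=C(/C)[C@@H](O[Si](C)(C)C(C)(C)C)C/C=C(\C)C[C@@H](O[Si](CC)(CC)CC)[C@@H]12
F9 | step 15 | 3β-(tert-butyldimethylsilyloxy)-8β-(triethylsilyloxy)-13-norgermacra-1(10)E,4Z-dien-6α,12-olide | C1C(=O)O[C@@H]2/C=C(/C)[C@@H](O[Si](C)(C)C(C)(C)C)C/C=C(\C)C[C@@H](O[Si](CC)(CC)CC)[C@@H]12
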